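**Plan**

1. Ring atoms carry quinic acid numbers (C1 quaternary, C5 the carbinol carbon cis to the carboxyl). Going backwards, the C1 carboxyl becomes a formyl group, the C5–O bond a lactonisation onto a C4=C5 alkene, and the C3/C4 diol a C3=C4 alkene. The ring is then cut at C1–C6 and C2–C3 into buta-1,3-diene and a 2-(caffeoyloxy)acrolein, and the enol ester C–O bond is cut last.
2. Enabling feature: C2 and C6, the two ring carbons flanking quaternary C1, are unsubstituted CH2 groups. C1 can therefore come from the α-carbon of an acrolein that already carries the caffeoyl ester oxygen and the future carboxyl carbon; the cyclohexane is the only ring.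
3. Forward order: diacetylcaffeoyl enol ester of a dioxanone, then the acyloxyacrolein, then the carbocycle by [4+2] cycloaddition, then the acid, the lactone bridge from C1 to C5, the alkene moved to C3=C4, the cis-diol, and global acid hydrolysis.
4. Stereochemistry: C1 comes from a chiral primary ammonium catalyst. C5 follows from oxygen delivery by the C1 carboxyl, and C4 and C3 from osmylation anti to the lactone bridge.

Key step: step 5

Assumption: the sense of induction of the binaphthyldiammonium catalyst with an acyclic diene is not certain, so the route is written with the (S)-diamine as the antipode giving the (S)-cycloadduct; the equally available (R)-diamine replaces it if the first run shows the opposite sense.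

**Route**

Step 1
Reactants: 1 caffeic acid
Product: 2 (E)-3-(3,4-diacetoxyphenyl)prop-2-enoic acid
Conditions: Ac2O, pyridine, 4-(dimethylamino)pyridine (cat.), 0 °C → rt; then ice/1 M HCl
Reagents that add atoms: acetic anhydride, CC(=O)OC(C)=O
Why: Base-promoted O-acetylation (nucleophilic acyl substitution) caps both phenols, which would otherwise be acylated in step 3 and oxidised in steps 6 to 9, as esters that the final acid hydrolysis removes.

Step 2
Reactants: 2 (E)-3-(3,4-diacetoxyphenyl)prop-2-enoic acid
Product: 3 (E)-3-(3,4-diacetoxyphenyl)prop-2-enoyl chloride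
Conditions: (COCl)2, Me2NCHO (cat.), CH2Cl2, 0 °C → rt; evaporate, use crude
Reagents that add atoms: oxalyl chloride, O=C(Cl)C(=O)Cl
Why: Formamide-catalysed acid chloride formation with oxalyl chloride is routine for this acid and leaves the aryl acetates and the E-alkene untouched.

Step 3
Reactants: 4 2,2-dimethyl-1,3-dioxan-5-one; 3 (E)-3-(3,4-diacetoxyphenyl)prop-2-enoyl chloride
Product: 6 2,2-dimethyl-4H-1,3-dioxin-5-yl (E)-3-(3,4-diacetoxyphenyl)prop-2-enoate, via potassium dioxinolate 5 (not isolated)
Conditions: KN(SiMe3)2, THF, −78 °C; then cannulated into 3, THF, −78 → −40 °C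
Reagents that add atoms: none
Why: Enolate O-acylation, in which the potassium enolate meets the hard acyl chloride in THF at low temperature and reacts at oxygen, so the later hindered tertiary ester is made while its carbon is still a planar enol carbon, and inverse addition keeps the enolate away from the aryl acetates.

Step 4
Reactants: 6 2,2-dimethyl-4H-1,3-dioxin-5-yl (E)-3-(3,4-diacetoxyphenyl)prop-2-enoate
Product: 7 3-oxoprop-1-en-2-yl (E)-3-(3,4-diacetoxyphenyl)prop-2-enoate [2-(3,4-diacetoxycinnamoyloxy)acrolein]
Conditions: PhMe, 110 °C, 2,6-di-tert-butyl-4-methylphenol (trace); evaporate, use at once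
Reagents that add atoms: none
Why: Retro-hetero-Diels–Alder reaction (thermal [4+2] cycloreversion) of the 4H-1,3-dioxin expels volatile acetone and releases the 2-acyloxyacrolein, the established entry to this class of dienophile.

Step 5
Reactants: 7 3-oxoprop-1-en-2-yl (E)-3-(3,4-diacetoxyphenyl)prop-2-enoate; 8 buta-1,3-diene
Product: 9 (S)-1-formylcyclohex-3-en-1-yl (E)-3-(3,4-diacetoxyphenyl)prop-2-enoate
Conditions: (S)-1,1'-binaphthyl-2,2'-diamine (10 mol %), HNTf2 (19 mol %), EtCN, 8 (10 equiv), sealed tube, −20 °C
Reagents that add atoms: none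
Why: One ammonium group of the catalyst condenses reversibly with the formyl group of 7, and the catalyst-bound, LUMO-lowered α-acyloxy iminium ion takes up s-cis butadiene in a concerted suprafacial [4+2] cycloaddition that forms C1–C6 and C2–C3 together, after which hydrolysis releases 9 and the catalyst. The closest known reaction type is the primary-ammonium-catalysed enantioselective Diels–Alder reaction of 2-acyloxyacroleins with dienes, within which butadiene and a cinnamoyloxy group are new partners. The cyclohexene ring closes by intermolecular [4+2] cycloaddition, both σ-bonds arising in the same pericyclic event. C1 is the only new stereocentre and is controlled by the axially chiral binaphthyl backbone, which holds the iminium ion, with the acyloxy carbonyl hydrogen-bonded to the second ammonium group, so that one enantioface is covered. The step needs only enantiofacial selectivity and chemoselectivity: symmetric butadiene removes regiochemical and endo/exo questions, and the ester-deactivated trans cinnamate alkene cannot form an iminium ion and stays out of the cycloaddition.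

Step 6
Reactants: 9 (S)-1-formylcyclohex-3-en-1-yl (E)-3-(3,4-diacetoxyphenyl)prop-2-enoate
Product: 10 (S)-1-{[(E)-3-(3,4-diacetoxyphenyl)prop-2-enoyl]oxy}cyclohex-3-ene-1-carboxylic acid
Conditions: NaClO2, NaH2PO4, 2-methyl-2-butene, t-BuOH–H2O, 0 °C → rt
Reagents that add atoms: sodium chlorite, [Na+].[O-]Cl=O
Why: Pinnick oxidation converts the non-enolisable α-acyloxy aldehyde into the acid near pH 4, where all esters are safe, while 2-methyl-2-butene intercepts HOCl before it can reach either alkene.

Step 7
Reactants: 10 (S)-1-{[(E)-3-(3,4-diacetoxyphenyl)prop-2-enoyl]oxy}cyclohex-3-ene-1-carboxylic acid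
Product: 11 (1S,4R,5R)-7-oxo-4-(phenylselanyl)-6-oxabicyclo[3.2.1]octan-1-yl (E)-3-(3,4-diacetoxyphenyl)prop-2-enoate (PhSe anti to the lactone oxygen)
Conditions: PhSeCl, CH2Cl2, −78 °C → rt
Reagents that add atoms: benzeneselenenyl chloride, Cl[Se]c1ccccc1
Why: Phenylselenolactonisation (electrophilic anti addition) closes the kinetically preferred γ-lactone at the nearer alkene carbon C5, so the C5–O bond is necessarily syn to the C1 carboxyl carbon and selenium sits anti at C4, both fixed by C1, while the ester-deactivated cinnamate alkene does not react at low temperature.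

Step 8
Reactants: 11 (1S,4R,5R)-7-oxo-4-(phenylselanyl)-6-oxabicyclo[3.2.1]octan-1-yl (E)-3-(3,4-diacetoxyphenyl)prop-2-enoate
Product: 13 (1S,5R)-7-oxo-6-oxabicyclo[3.2.1]oct-3-en-1-yl (E)-3-(3,4-diacetoxyphenyl)prop-2-enoate, via selenoxide 12 (not isolated)
Conditions: 30% aq. H2O2 (3 equiv), THF, 0 °C → rt
Reagents that add atoms: none
Why: Selenide oxidation followed by selenoxide syn-elimination places the alkene at C3=C4, because elimination toward C5 would give a bridgehead enol ester, and the neutral conditions spare the aryl acetates that an amidine base might attack.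

Step 9
Reactants: 13 (1S,5R)-7-oxo-6-oxabicyclo[3.2.1]oct-3-en-1-yl (E)-3-(3,4-diacetoxyphenyl)prop-2-enoate
Product: 14 (1S,3R,4R,5R)-3,4-dihydroxy-7-oxo-6-oxabicyclo[3.2.1]octan-1-yl (E)-3-(3,4-diacetoxyphenyl)prop-2-enoate [1-O-(di-O-acetylcaffeoyl)-1,5-quinide]
Conditions: OsO4 (2 mol %), N-methylmorpholine N-oxide (1.1 equiv), acetone–H2O, 0 °C
Reagents that add atoms: osmium tetroxide, O=[Os](=O)(=O)=O (transfers both oxygen atoms); N-methylmorpholine N-oxide, C[N+]1([O-])CCOCC1, and water, O (restore them to osmium)
Why: Upjohn syn-dihydroxylation, in which OsO4 adds suprafacially to the strained cis ring alkene from the face opposite the lactone bridge and so sets C3 and C4 anti to the C5–O bond, while the conjugated trans cinnamate alkene should react distinctly more slowly without an accelerating ligand and is further protected by limiting the oxidant.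

Step 10
Reactants: 14 1-O-(di-O-acetylcaffeoyl)-1,5-quinide
Product: 15 1-O-caffeoylquinic acid
Conditions: 2 M aq. HCl–THF (1:3), rt, several days
Reagents that add atoms: water, O
Why: Acid-catalysed ester hydrolysis cleaves the two aryl acetates and opens the strained bicyclic γ-lactone, whereas the conjugated, hindered tertiary cinnamate resists and the acidic medium avoids base-induced acyl migration, a global deprotection established for 1-O-(diacetylcaffeoyl)quinide derivatives.

**Compound list**

1 | caffeic acid | O=C(O)/C=C/c1ccc(O)c(O)c1 | starting material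
2 | (E)-3-(3,4-diacetoxyphenyl)prop-2-enoic acid | O=C(O)/C=C/c1ccc(OC(C)=O)c(OC(C)=O)c1 | intermediate
3 | (E)-3-(3,4-diacetoxyphenyl)prop-2-enoyl chloride | O=C(Cl)/C=C/c1ccc(OC(C)=O)c(OC(C)=O)c1 | intermediate
4 | 2,2-dimethyl-1,3-dioxan-5-one | CC1(C)OCC(=O)CO1 | starting material
5 | potassium 2,2-dimethyl-4H-1,3-dioxin-5-olate (formed in the flask) | CC1(C)OCC([O-])=CO1.[K+] | intermediate
6 | 2,2-dimethyl-4H-1,3-dioxin-5-yl (E)-3-(3,4-diacetoxyphenyl)prop-2-enoate | O=C(/C=C/c1ccc(OC(C)=O)c(OC(C)=O)c1)OC1=COC(C)(C)OC1 | intermediate
7 | 3-oxoprop-1-en-2-yl (E)-3-(3,4-diacetoxyphenyl)prop-2-enoate | C=C(C=O)OC(=O)/C=C/c1ccc(OC(C)=O)c(OC(C)=O)c1 | intermediate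
8 | buta-1,3-diene | C=CC=C | starting material
9 | (S)-1-formylcyclohex-3-en-1-yl (E)-3-(3,4-diacetoxyphenyl)prop-2-enoate | O=C(/C=C/c1ccc(OC(C)=O)c(OC(C)=O)c1)O[C@]1(C=O)CC=CCC1 | intermediate
10 | (S)-1-{[(E)-3-(3,4-diacetoxyphenyl)prop-2-enoyl]oxy}cyclohex-3-ene-1-carboxylic acid | O=C(/C=C/c1ccc(OC(C)=O)c(OC(C)=O)c1)O[C@]1(C(=O)O)CC=CCC1 | intermediate
11 | (1S,4R,5R)-7-oxo-4-(phenylselanyl)-6-oxabicyclo[3.2.1]octan-1-yl (E)-3-(3,4-diacetoxyphenyl)prop-2-enoate | O=C(/C=C/c1ccc(OC(C)=O)c(OC(C)=O)c1)O[C@@]12C[C@@H](OC1=O)[C@H]([Se]c1ccccc1)CC2 | intermediate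
12 | (1S,4R,5R)-7-oxo-4-(phenylseleninyl)-6-oxabicyclo[3.2.1]octan-1-yl (E)-3-(3,4-diacetoxyphenyl)prop-2-enoate, either configuration at selenium (formed in the flask) | O=C(/C=C/c1ccc(OC(C)=O)c(OC(C)=O)c1)O[C@@]12C[C@@H](OC1=O)[C@H]([Se](=O)c1ccccc1)CC2 | intermediate
13 | (1S,5R)-7-oxo-6-oxabicyclo[3.2.1]oct-3-en-1-yl (E)-3-(3,4-diacetoxyphenyl)prop-2-enoate | O=C(/C=C/c1ccc(OC(C)=O)c(OC(C)=O)c1)O[C@@]12C[C@@H](OC1=O)C=CC2 | intermediate
14 | (1S,3R,4R,5R)-3,4-dihydroxy-7-oxo-6-oxabicyclo[3.2.1]octan-1-yl (E)-3-(3,4-diacetoxyphenyl)prop-2-enoate | O=C(/C=C/c1ccc(OC(C)=O)c(OC(C)=O)c1)O[C@@]12C[C@@H](OC1=O)[C@H](O)[C@H](O)C2 | intermediate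
15 | 1-O-caffeoylquinic acid (1-O-[(E)-3-(3,4-dihydroxyphenyl)prop-2-enoyl]quinic acid) | O=C(/C=C/c1ccc(O)c(O)c1)O[C@]1(C(=O)O)C[C@@H](O)[C@H](O)[C@H](O)C1 | target

**Step count and risks**

Total steps: 10. Longest linear sequence: 10 (from 1; 4 enters at step 3 and 8 at step 5).

Steps most likely to fail:

1. Step 5. Unactivated butadiene may add so slowly to the iminium ion that polymerisation of the acrolein or acyl transfer from the enol ester to the amine catalyst overtakes the cycloaddition. Facial discrimination with an acyclic diene may also be insufficient or of the unexpected sense. The fallback sets out from 7 and 8 and returns at 9. Covalent iminium activation is replaced by a chiral cationic boron Lewis acid, 3,3-diphenyl-1-(o-tolyl)tetrahydro-1H,3H-pyrrolo[1,2-c][1,3,2]oxazaborole protonated by HNTf2 (antipode chosen to give the S adduct), in CH2Cl2 at −78 to −40 °C. Butadiene itself and 2-substituted acroleins are established partners for this catalyst class. Stereocontrol then rests on coordination of the formyl oxygen to boron and no longer on an iminium ion; no new compound is formed (F0).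

2. Step 9. Osmylation of the cinnamate alkene may compete with that of the ring alkene, leading to over-oxidation. The fallback sets out from 13 and returns at 15.
   - 13 is epoxidised with 3-chloroperbenzoic acid (CH2Cl2, Na2HPO4, rt). The conjugated ester is inert to this peracid, which approaches anti to the lactone bridge, and the product is the 3,4-epoxide F1.
   - Acetyl bromide (CH2Cl2, 0 °C) opens the oxirane by O-acetylation and backside attack of bromide. This gives the trans bromo acetate F2, with the acetoxy group anti and bromine syn to the lactone bridge. It is drawn with bromine at C3; the regioisomer converges in the next operation.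
   - AgOAc in moist AcOH replaces bromine with inversion through participation of the neighbouring acetate (Woodward cis-hydroxylation logic). This leaves the cis-3,4-diol monoacetate F3 with both oxygens anti to the lactone.
   - F3 is submitted to the conditions of step 10, which also cleave the secondary acetate, and the route is rejoined at 15.

3. Step 3. Acetyl transfer from the aryl acetates to the enolate, C-acylation, or self-condensation of the dioxanone enolate may erode the enol ester. The fallback sets out from 4 and returns at 6. 4 is silylated (Me3SiCl, Et3N, NaI, MeCN) to 2,2-dimethyl-5-(trimethylsilyloxy)-4H-1,3-dioxin F4. This neutral enol silane is O-acylated by 3 under CuCl catalysis in 1,3-dimethyl-2-imidazolidinone, a known conversion of silyl enol ethers into enol esters, so no free potassium enolate meets the aryl acetates.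

**Further compounds**

F0 | step 5 | none | none
F1 | step 9 | 3,4-epoxide of 13, oxirane oxygen anti to the lactone bridge | O=C(/C=C/c1ccc(OC(C)=O)c(OC(C)=O)c1)O[C@@]12C[C@@H](OC1=O)[C@@H]3O[C@@H]3C2
F2 | step 9 | 4-acetoxy-3-bromo-7-oxo-6-oxabicyclo[3.2.1]octan-1-yl (E)-3-(3,4-diacetoxyphenyl)prop-2-enoate, 4-OAc anti and 3-Br syn to the lactone bridge | O=C(/C=C/c1ccc(OC(C)=O)c(OC(C)=O)c1)O[C@@]12C[C@@H](OC1=O)[C@H](OC(C)=O)[C@@H](Br)C2
F3 | step 9 | 4-acetoxy-3-hydroxy-7-oxo-6-oxabicyclo[3.2.1]octan-1-yl (E)-3-(3,4-diacetoxyphenyl)prop-2-enoate, both oxygens anti to the lactone bridge | O=C(/C=C/c1ccc(OC(C)=O)c(OC(C)=O)c1)O[C@@]12C[C@@H](OC1=O)[C@H](OC(C)=O)[C@H](O)C2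
F4 | step 3 | 2,2-dimethyl-5-(trimethylsilyloxy)-4H-1,3-dioxin | CC1(C)OCC(O[Si](C)(C)C)=CO1
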